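**Retrosynthetic overview**
- Target ⇐ tricyclic diol by double angeloylation (last step).
- Cyclobutane last: C10–C11 bond by 4-exo opening of the 9,10-epoxide of a cis-fused bicyclic enone by its own C11 enolate; this also fixes the C9 oxygen.
- Seven-membered ring by ring-closing metathesis (C9=C10) of a cis-4-isopropenyl-5-alkylcyclohexenone; C7 carbinol by asymmetric allylation.
- Six-membered enone ring with both side-chain carbons (C6 on C5, C10 on C4) by dearomatising nucleophile/MeI/CO double addition to (3-methylanisole)Cr(CO)3; the cis relationship is then set by kinetic enolate protonation.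
- Ring order: six-membered ring (from the arene) → seven-membered ring → four-membered ring.

Atom labels used below: C1 ring C=O, C2=C3(CH3), C4 and C11 the cyclobutane CH next to C3 and C1, C5 the cyclobutane CH bearing C6(CH3)2, C7 and C9 the oxygenated carbons, C8 the CH2 between them, C10 the quaternary C–CH3. The target is (4R,5S,7S,9S,10R,11R).

Assumption: racemic material is carried through steps 1–5, and the single enantiomer is secured in step 6 by reagent-controlled allylation of both enantiomers and separation of the two resulting diastereomers (at most half of the material is used).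

Step 1
Reactants: 1 3-methylanisole; 2 hexacarbonylchromium Cr(CO)6
Product: 3 racemic tricarbonyl(η6-3-methylanisole)chromium
Conditions: Cr(CO)6, Bu2O–THF 10:1, 140 °C, 24 h
Reagents that add atoms: none
Why: Thermal arene–metal complexation (exchange of three CO ligands) of the electron-rich arene gives the racemic planar-chiral Cr(CO)3 complex, whose ring is now electrophilic.

Step 2
Reactants: 3 racemic tricarbonyl(η6-3-methylanisole)chromium; 4 isobutyronitrile
Product: 6 rac-trans-2-(6-acetyl-3-methoxy-5-methylcyclohexa-2,4-dien-1-yl)-2-methylpropanenitrile, via lithium cyclohexadienyl chromate 5 (not isolated)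
Conditions: 4, LiN(iPr)2, THF, −78 °C; add 3, THF–HMPA, −78 °C; MeI, CO (4 bar), −78 → 20 °C
Reagents that add atoms: iodomethane, CI; carbon monoxide, [C-]#[O+]
Why: Proposed new method: the lithiated nitrile adds exo to the ring carbon meta to OMe (C5) as in Semmelhack additions to anisole complexes, and at −78 °C in THF–HMPA methylation at chromium, CO insertion and endo acyl migration to the dienyl terminus para to OMe (C4) should outrun dissociation of the carbanion, after which CO releases the trans-acetyl methoxydiene; the closest known reaction is the Kündig nucleophile/alkyl halide/CO trans double addition to arene–Cr(CO)3 complexes (established for dithianyl and organolithium nucleophiles), stretched here to a nitrile-stabilised nucleophile and a methyl-flanked acylation site.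

Step 3
Reactants: 6 rac-trans-2-(6-acetyl-3-methoxy-5-methylcyclohexa-2,4-dien-1-yl)-2-methylpropanenitrile
Product: 8 rac-cis-2-(6-acetyl-3-methoxy-5-methylcyclohexa-2,4-dien-1-yl)-2-methylpropanenitrile, via potassium trienolate 7 (not isolated)
Conditions: KN(SiMe3)2 (0.95 equiv), THF, −78 → −20 °C; then AcOH, THF, −78 °C; used crude
Reagents that add atoms: none
Why: Equilibrating deprotonation removes the C4 hydrogen (α to the acetyl group and dienylic) to give the planar cross-conjugated trienolate, in which C5 is the only sp3 ring atom, so kinetic C-protonation (Zimmerman-type enolate protonation) comes from the face opposite the 2-cyanopropan-2-yl group and installs the contra-thermodynamic cis relationship of the C4 and C5 substituents.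

Step 4
Reactants: 8 rac-cis-2-(6-acetyl-3-methoxy-5-methylcyclohexa-2,4-dien-1-yl)-2-methylpropanenitrile
Product: 9 rac-cis-2-[3-methoxy-5-methyl-6-(prop-1-en-2-yl)cyclohexa-2,4-dien-1-yl]-2-methylpropanenitrile
Conditions: Cp2Ti(μ-CH2)(μ-Cl)AlMe2 (Tebbe reagent), pyridine, THF, −40 → 0 °C
Reagents that add atoms: Tebbe reagent, C[Al-]1(C)C[Ti](C2C=CC=C2)(C2C=CC=C2)[Cl+]1
Why: Tebbe methylenation (carbonyl olefination) is non-basic, so the epimerisable C4 centre is not touched, and the ketone reacts much faster than the hindered tertiary nitrile or the enol ether.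

Step 5
Reactants: 9 rac-cis-2-[3-methoxy-5-methyl-6-(prop-1-en-2-yl)cyclohexa-2,4-dien-1-yl]-2-methylpropanenitrile
Product: 11 rac-cis-2-methyl-2-[3-methyl-5-oxo-2-(prop-1-en-2-yl)cyclohex-3-en-1-yl]propanal, via dienol ether aldehyde 10 (not isolated)
Conditions: iBu2AlH, toluene, −78 °C; then 1 M HCl, THF, 0 °C
Reagents that add atoms: water, O
Why: Nitrile half-reduction with iBu2AlH stops at the N-alumino imine, and aqueous acid then hydrolyses the imine to the neopentyl aldehyde and the 2-methoxydiene (protonation at C11) to the conjugated enone without touching the C4 or C5 stereocentres.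

Step 6
Reactants: 11 rac-cis-2-methyl-2-[3-methyl-5-oxo-2-(prop-1-en-2-yl)cyclohex-3-en-1-yl]propanal; 12 (−)-B-allyldiisopinocampheylborane
Product: 13 (4S,5R)-5-[(3S)-3-hydroxy-2-methylhex-5-en-2-yl]-3-methyl-4-(prop-1-en-2-yl)cyclohex-2-en-1-one
Conditions: 12 (1.2 equiv), Et2O, −78 °C; then HOCH2CH2NH2; chromatographic separation from the (4R,5S,3'S) diastereomer
Reagents that add atoms: none
Why: Brown asymmetric allylboration is reagent-controlled (Si-face attack through a chair transition state) and much faster on the aldehyde than on the enone, so C7 is set as S in both enantiomers of racemic 11, and separating the two resulting diastereomers secures the single-enantiomer series.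

Step 7
Reactants: 13 (4S,5R)-5-[(3S)-3-hydroxy-2-methylhex-5-en-2-yl]-3-methyl-4-(prop-1-en-2-yl)cyclohex-2-en-1-one
Product: 14 (4S,5R)-3-methyl-5-[(3S)-2-methyl-3-(triethylsilyloxy)hex-5-en-2-yl]-4-(prop-1-en-2-yl)cyclohex-2-en-1-one
Conditions: Et3SiOTf, 2,6-lutidine, CH2Cl2, −78 °C
Reagents that add atoms: triethylsilyl trifluoromethanesulfonate, CC[Si](CC)(CC)OS(=O)(=O)C(F)(F)F
Why: Silyl ether formation masks the C7 hydroxyl so that it can neither direct the epoxidation in step 9 nor open the epoxide as an alkoxide in step 10.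

Step 8
Reactants: 14 (4S,5R)-3-methyl-5-[(3S)-2-methyl-3-(triethylsilyloxy)hex-5-en-2-yl]-4-(prop-1-en-2-yl)cyclohex-2-en-1-one
Product: 15 (4aS,8S,9aR)-4,5,9,9-tetramethyl-8-(triethylsilyloxy)-1,4a,7,8,9,9a-hexahydro-2H-benzo[7]annulen-2-one
Conditions: second-generation Grubbs catalyst RuCl2(=CHPh)(PCy3)(H2IMes) (5 mol %), CH2Cl2 (2 mM), 40 °C
Reagents that add atoms: none
Why: Ring-closing metathesis between the isopropenyl and allyl groups, which are cis on the six-membered ring, closes the seven-membered ring with its trisubstituted C9=C10 ring alkene, driven by loss of ethene.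

Step 9
Reactants: 15 (4aS,8S,9aR)-4,5,9,9-tetramethyl-8-(triethylsilyloxy)-1,4a,7,8,9,9a-hexahydro-2H-benzo[7]annulen-2-one
Product: 16 (4R,5R,7S,9S,10R)-9,10-epoxide of 15 (oxirane on the face opposite the six-membered ring and the C7 silyloxy group)
Conditions: mCPBA, NaHCO3, CH2Cl2, 0 °C
Reagents that add atoms: 3-chloroperbenzoic acid, OOC(=O)c1cccc(Cl)c1
Why: Prilezhaev epoxidation occurs only at the electron-rich trisubstituted alkene and from the convex face of the cis-fused bicycle, anti to the six-membered ring carbons and to the C7 silyloxy group.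

Step 10
Reactants: 16 (4R,5R,7S,9S,10R)-9,10-epoxide of 15
Product: 18 (1R,2R,3S,5S,7S,8R)-3,5-dihydroxy-2,6,6,9-tetramethyltricyclo[5.4.0.0(2,8)]undec-9-en-11-one, via silyl-protected tricyclic alcohol 17 (not isolated)
Conditions: LiN(iPr)2, THF, −78 → 25 °C; then 1 M HCl, THF, 0 °C
Reagents that add atoms: none
Why: Proposed new method: kinetic deprotonation of the enone at C11 gives the cross-conjugated lithium enolate, which opens the epoxide at the tertiary carbon C10 from the side opposite oxygen in a 4-exo-tet SN2 closure (O-alkylation would need a bridgehead enol ether and is excluded), forming the cyclobutane and quaternary C10 with inversion and leaving the C9 oxygen anti to C11 as in the target, after which acid removes the silyl group; the closest known reactions are the Stork epoxynitrile cyclisation to cyclobutanes and the enolate alkylations that close the cyclobutane of pinane-type bicyclo[3.1.1]heptanones, here combined with a ketone enolate and an epoxide.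

Step 11
Reactants: 18 (1R,2R,3S,5S,7S,8R)-3,5-dihydroxy-2,6,6,9-tetramethyltricyclo[5.4.0.0(2,8)]undec-9-en-11-one; 19 angelic acid
Product: 20 (1R,2R,3S,5S,7S,8R)-2,6,6,9-tetramethyl-11-oxotricyclo[5.4.0.0(2,8)]undec-9-ene-3,5-diyl bis[(2Z)-2-methylbut-2-enoate]
Conditions: 19 (6 equiv), 2,4,6-Cl3C6H2COCl (6 equiv), Et3N, toluene, 20 °C; then 18, 80 °C
Reagents that add atoms: angelic acid (second equivalent of 19; each hydroxyl takes up one angeloyl group), C/C=C(/C)C(=O)O
Why: Yamaguchi-type mixed-anhydride esterification without a nucleophilic amine catalyst acylates both hindered secondary alcohols, each with one molecule of the angelic 2,4,6-trichlorobenzoic anhydride, and keeps the Z (angelate) geometry because no reversible conjugate addition to the acyl donor can occur.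

**Compound list**
1 | 3-methylanisole | COc1cccc(C)c1 | starting material
2 | hexacarbonylchromium, Cr(CO)6 | [Cr].[C-]#[O+].[C-]#[O+].[C-]#[O+].[C-]#[O+].[C-]#[O+].[C-]#[O+] | starting material
3 | racemic tricarbonyl(η6-3-methylanisole)chromium (written as arene plus Cr(CO)3) | COc1cccc(C)c1.[Cr].[C-]#[O+].[C-]#[O+].[C-]#[O+] | intermediate
4 | isobutyronitrile | CC(C)C#N | starting material
5 | lithium tricarbonyl[η5-6-(2-cyanopropan-2-yl)-2-methoxy-4-methylcyclohexadienyl]chromate, racemic | [Li+].COC1=CC(C)=CC(C(C)(C)C#N)[CH-]1.[Cr].[C-]#[O+].[C-]#[O+].[C-]#[O+] | intermediate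
6 | rac-trans-2-(6-acetyl-3-methoxy-5-methylcyclohexa-2,4-dien-1-yl)-2-methylpropanenitrile | N#CC(C)(C)[C@@H]1C=C(OC)C=C(C)[C@H]1C(C)=O | intermediate
7 | potassium trienolate of 6 (C4 planar), racemic | [K+].N#CC(C)(C)[C@@H]1C=C(OC)C=C(C)C1=C(C)[O-] | intermediate
8 | rac-cis-2-(6-acetyl-3-methoxy-5-methylcyclohexa-2,4-dien-1-yl)-2-methylpropanenitrile | N#CC(C)(C)[C@@H]1C=C(OC)C=C(C)[C@@H]1C(C)=O | intermediate
9 | rac-cis-2-[3-methoxy-5-methyl-6-(prop-1-en-2-yl)cyclohexa-2,4-dien-1-yl]-2-methylpropanenitrile | N#CC(C)(C)[C@@H]1C=C(OC)C=C(C)[C@@H]1C(C)=C | intermediate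
10 | rac-cis-2-[3-methoxy-5-methyl-6-(prop-1-en-2-yl)cyclohexa-2,4-dien-1-yl]-2-methylpropanal | O=CC(C)(C)[C@@H]1C=C(OC)C=C(C)[C@@H]1C(C)=C | intermediate
11 | rac-cis-2-methyl-2-[3-methyl-5-oxo-2-(prop-1-en-2-yl)cyclohex-3-en-1-yl]propanal | O=CC(C)(C)[C@@H]1CC(=O)C=C(C)[C@@H]1C(C)=C | intermediate
12 | (−)-B-allyldiisopinocampheylborane (from (+)-α-pinene) | C=CCB([C@@H]1C[C@@H]2C[C@H]([C@H]1C)C2(C)C)[C@@H]1C[C@@H]2C[C@H]([C@H]1C)C2(C)C | starting material
13 | (4S,5R)-5-[(3S)-3-hydroxy-2-methylhex-5-en-2-yl]-3-methyl-4-(prop-1-en-2-yl)cyclohex-2-en-1-one | C=CC[C@H](O)C(C)(C)[C@@H]1CC(=O)C=C(C)[C@@H]1C(C)=C | intermediate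
14 | (4S,5R)-3-methyl-5-[(3S)-2-methyl-3-(triethylsilyloxy)hex-5-en-2-yl]-4-(prop-1-en-2-yl)cyclohex-2-en-1-one | C=CC[C@H](O[Si](CC)(CC)CC)C(C)(C)[C@@H]1CC(=O)C=C(C)[C@@H]1C(C)=C | intermediate
15 | (4aS,8S,9aR)-4,5,9,9-tetramethyl-8-(triethylsilyloxy)-1,4a,7,8,9,9a-hexahydro-2H-benzo[7]annulen-2-one (cis-fused) | CC[Si](CC)(CC)O[C@H]1CC=C(C)[C@H]2C(C)=CC(=O)C[C@H]2C1(C)C | intermediate
16 | (4R,5R,7S,9S,10R)-9,10-epoxide of 15 | CC[Si](CC)(CC)O[C@H]1C[C@@H]2O[C@]2(C)[C@H]3C(C)=CC(=O)C[C@H]3C1(C)C | intermediate
17 | (1R,2R,3S,5S,7S,8R)-3-hydroxy-2,6,6,9-tetramethyl-5-(triethylsilyloxy)tricyclo[5.4.0.0(2,8)]undec-9-en-11-one | CC[Si](CC)(CC)O[C@H]1C[C@H](O)[C@@]2(C)[C@@H]3C(=O)C=C(C)[C@H]2[C@@H]3C1(C)C | intermediate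
18 | (1R,2R,3S,5S,7S,8R)-3,5-dihydroxy-2,6,6,9-tetramethyltricyclo[5.4.0.0(2,8)]undec-9-en-11-one | O[C@H]1C[C@H](O)[C@@]2(C)[C@@H]3C(=O)C=C(C)[C@H]2[C@@H]3C1(C)C | intermediate
19 | angelic acid, (2Z)-2-methylbut-2-enoic acid | C/C=C(/C)C(=O)O | starting material
20 | (1R,2R,3S,5S,7S,8R)-2,6,6,9-tetramethyl-11-oxotricyclo[5.4.0.0(2,8)]undec-9-ene-3,5-diyl bis[(2Z)-2-methylbut-2-enoate] | C/C=C(/C)C(=O)O[C@H]1C[C@H](OC(=O)/C(C)=C\C)[C@@]2(C)[C@@H]3C(=O)C=C(C)[C@H]2[C@@H]3C1(C)C | target

Total step count: 11. Longest linear sequence: 11 steps (1 → 20).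

**Steps most likely to fail, with fallbacks**

Step 2 (acylative dearomatisation). Nitrile-stabilised carbanions add reversibly to arene–Cr(CO)3 complexes, so methylation may simply return 3, and the methyl group next to C4 may divert the acyl group to C11. The fallback sets out from 3 and 4 and uses protonation in place of acyl transfer. Lithiated 4 is added to 3 and quenched with CF3CO2H at −78 °C, then aqueous HCl (Semmelhack protonation, which outruns dissociation), giving rac-2-methyl-2-(3-methyl-5-oxocyclohex-3-en-1-yl)propanenitrile F1. HC(OMe)3/TsOH converts it into the linear methyl dienol ether rac-2-(5-methoxy-3-methylcyclohexa-2,4-dien-1-yl)-2-methylpropanenitrile F2. Its terminal carbon C4 is then acetylated with Ac2O/BF3·OEt2 to the push–pull dienone rac-2-(2-acetyl-5-methoxy-3-methylcyclohexa-2,4-dien-1-yl)-2-methylpropanenitrile F3. Deprotonation of F3 at C11 with KN(SiMe3)2 gives the same trienolate, so the route is rejoined at 7.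

Step 10 (cyclobutane closure by enolate attack on a tertiary epoxide carbon). The lithium enolate may be too unreactive, or may equilibrate to the extended dienolate and destroy the epoxide. The fallback sets out from 16 and changes from an anionic SN2 closure to a Lewis-acid closure. The C11 enolate is trapped with tBuMe2SiCl to give the cross-conjugated tert-butyldimethylsilyl dienol ether of 16 F4. Me2AlCl or BF3·OEt2 in CH2Cl2 at −78 °C then activates the epoxide so that the enol ether carbon C11 captures the developing tertiary cation at C10 from the side opposite the oxygen (Mukaiyama-type epoxide opening; the C9–O bond is not touched). Aqueous work-up returns the route at 17.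

Step 11 (double angeloylation). Both hydroxyls are neopentyl-type and the one at C9 sits next to the quaternary cyclobutane carbon, so acylation may stop at a monoester, and forcing it risks isomerisation to tiglate. The fallback sets out from 18 and builds the Z alkenes on the esters instead of carrying them in. Diol 18 is acylated with 2-[bis(2,2,2-trifluoroethoxy)phosphoryl]propanoic acid (N,N'-dicyclohexylcarbodiimide, 4-(dimethylamino)pyridine, CH2Cl2), which reacts through a small, reactive phosphonoketene and has no alkene to isomerise, giving (1R,2R,3S,5S,7S,8R)-2,6,6,9-tetramethyl-11-oxotricyclo[5.4.0.0(2,8)]undec-9-ene-3,5-diyl bis{2-[bis(2,2,2-trifluoroethoxy)phosphoryl]propanoate} F5. A double Still–Gennari olefination (KN(SiMe3)2, 18-crown-6, THF, −78 °C; then acetaldehyde) forms both (Z)-2-methylbut-2-enoates; the bridgehead position C11 cannot enolise, so the ketone is not disturbed. The route is rejoined at 20.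

**Further compounds**
F1 | step 2 | rac-2-methyl-2-(3-methyl-5-oxocyclohex-3-en-1-yl)propanenitrile | N#CC(C)(C)[C@@H]1CC(=O)C=C(C)C1
F2 | step 2 | rac-2-(5-methoxy-3-methylcyclohexa-2,4-dien-1-yl)-2-methylpropanenitrile | N#CC(C)(C)[C@@H]1CC(OC)=CC(C)=C1
F3 | step 2 | rac-2-(2-acetyl-5-methoxy-3-methylcyclohexa-2,4-dien-1-yl)-2-methylpropanenitrile | N#CC(C)(C)[C@@H]1CC(OC)=CC(C)=C1C(C)=O
F4 | step 10 | tert-butyldimethylsilyl dienol ether of 16 (C11=C1–OSi) | CC[Si](CC)(CC)O[C@H]1C[C@@H]2O[C@]2(C)[C@H]3C(C)=CC(O[Si](C)(C)C(C)(C)C)=C[C@H]3C1(C)C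
F5 | step 11 | (1R,2R,3S,5S,7S,8R)-2,6,6,9-tetramethyl-11-oxotricyclo[5.4.0.0(2,8)]undec-9-ene-3,5-diyl bis{2-[bis(2,2,2-trifluoroethoxy)phosphoryl]propanoate} | CC(P(=O)(OCC(F)(F)F)OCC(F)(F)F)C(=O)O[C@H]1C[C@H](OC(=O)C(C)P(=O)(OCC(F)(F)F)OCC(F)(F)F)[C@@]2(C)[C@@H]3C(=O)C=C(C)[C@H]2[C@@H]3C1(C)C
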